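The retrosynthesis first removes the O-benzyl group of a protected enol. It then opens the butenolide (numbering O1, C2 = C=O, C3 = C–OH, C4 = C–Ph, C5 = quaternary) at C3=C4 (aldol condensation) and at O1–C2 (acylation), which leaves the tertiary alcohol PhCO–C(OH)(CO2Me)–CH2Ar 10.
In 10, one stroke cuts the bond from the benzylic CH2 to the quaternary carbon and the chroman bond C4–C4a, and C4 is reconnected to C8a. This gives the vicinal tricarbonyl ester 7 and the dearomatised spiro triene 4, which goes back through spirodienone 3 to raspberry ketone 1.
Enabling feature: on the benzene ring of the chroman, O1 (on C8a), the ring methylene C4 (on the ortho carbon C4a) and the side-chain CH2 (on C6, para to O1) form the 1,2,4-pattern that a 1,2-shift of C4 from C8a to C4a leaves behind. The dihydropyran ring can therefore be stored as a five-membered oxolane spiro-fused at C8a of a 4-methylidenecyclohexa-2,5-diene, whose exocyclic CH2 is the future benzylic carbon and a strong π-nucleophile.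
Forward order: oxolane ring by oxidative dearomatising spirocyclisation, then methylenation, then the key step (C–C union, stereocentre, oxolane-to-dihydropyran expansion, rearomatisation), then the butenolide ring (acylation, aldol condensation), then debenzylation.
Stereochemistry: the only stereocentre, the quaternary carbon (R), is set in the key step by a chiral Cu(II)–bis(oxazoline) chelate of 7. Being quaternary, it cannot epimerise afterwards.

Key step: step 6

Assumption: the induction in step 6 follows the accepted square-planar chelate model of Cu(II)–bis(oxazoline) complexes with α-keto esters; of the two equally available ligand enantiomers, the one that gives the (R)-product (si-face attack) is meant.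

Step 1
Reactants: 1 4-(4-hydroxyphenyl)butan-2-one (raspberry ketone)
Product: 2 4-(3-hydroxy-3-methylbutyl)phenol
Conditions: MeMgBr (2.5 equiv), THF, 0 °C to rt; then H2O
Reagents that add atoms: methylmagnesium bromide, C[Mg]Br
Why: Grignard addition to the methyl ketone, in which the first equivalent only deprotonates the phenol to an inert magnesium phenoxide; no stereocentre is formed.

Step 2
Reactants: 2 4-(3-hydroxy-3-methylbutyl)phenol
Product: 3 2,2-dimethyl-1-oxaspiro[4.5]deca-6,9-dien-8-one
Conditions: PhI(OAc)2 (1.1 equiv), HFIP/CH2Cl2, 0 °C
Reagents that add atoms: none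
Why: Hypervalent-iodine oxidative dearomatisation of a para-substituted phenol with 5-exo capture of the para carbon by the tethered tertiary alcohol, a well-precedented spiroetherification helped by the gem-dimethyl effect; the spiro carbon lies on a mirror plane, so no stereocentre arises.

Step 3
Reactants: 3 2,2-dimethyl-1-oxaspiro[4.5]deca-6,9-dien-8-one
Product: 4 2,2-dimethyl-8-methylidene-1-oxaspiro[4.5]deca-6,9-diene
Conditions: Ph3PCH3Br, KOtBu, THF, 0 °C; then 3, −78 to 0 °C; filtration through basic alumina, used at once
Reagents that add atoms: methyltriphenylphosphonium bromide, C[P+](c1ccccc1)(c1ccccc1)c1ccccc1.[Br-]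
Why: Wittig methylenation, in which the non-stabilised ylide adds 1,2 to the non-enolisable cross-conjugated dienone as known for 4,4-disubstituted cyclohexadienones and quinone monoketals, and the strictly basic medium keeps the acid-labile triene intact.

Step 4
Reactants: 5 methyl 3-oxo-3-phenylpropanoate (methyl benzoylacetate)
Product: 6 methyl 2-diazo-3-oxo-3-phenylpropanoate
Conditions: p-ABSA, Et3N, MeCN, 0 °C to rt
Reagents that add atoms: 4-acetamidobenzenesulfonyl azide (p-ABSA), CC(=O)Nc1ccc(cc1)S(=O)(=O)N=[N+]=[N-]
Why: Regitz diazo transfer to the doubly activated methylene group of a β-keto ester.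

Step 5
Reactants: 6 methyl 2-diazo-3-oxo-3-phenylpropanoate
Product: 7 methyl 2,3-dioxo-3-phenylpropanoate
Conditions: DMDO (dried acetone solution), 0 °C to rt; evaporation, used directly
Reagents that add atoms: dimethyldioxirane, CC1(C)OO1
Why: Oxygen-atom transfer from the dioxirane to the diazo carbon with loss of N2, the known entry to anhydrous vicinal tricarbonyl compounds, whose by-products are all volatile so that no hydrate forms.

Step 6
Reactants: 4 2,2-dimethyl-8-methylidene-1-oxaspiro[4.5]deca-6,9-diene; 7 methyl 2,3-dioxo-3-phenylpropanoate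
Product: 10 methyl (2R)-2-[(2,2-dimethyl-3,4-dihydro-2H-chromen-6-yl)methyl]-2-hydroxy-3-oxo-3-phenylpropanoate, via spiro cyclohexadienyl cation 8 (not isolated), via ring-expanded oxocarbenium ion 9 (not isolated)
Conditions: [Cu(t-Bu-box)](SbF6)2 (10 mol %; ligand enantiomer chosen for the (R)-alcohol), 2,6-di-tert-butylpyridine (10 mol %), 4 Å MS, CH2Cl2, −78 to −40 °C, slow addition of 4 to the preformed 7/catalyst chelate
Reagents that add atoms: none
Why: Proposed new method: the square-planar Cu(II)–box chelate of 7 (ester C=O and central C=O bound) exposes the si face of the central, most electrophilic carbonyl, which is attacked by the exocyclic CH2 of triene 4 to give the new C–C bond, the (R)-configured copper alkoxide and the spiro cyclohexadienyl (Wheland-type) cation 8. Because 8 has no allylic hydrogen with which to finish an ene reaction, its charge at C6 (spiro numbering) is quenched by a suprafacial 1,2-shift (Wagner–Meerwein) of the ring methylene C4 from the spiro carbon C5 to C6, which turns the five-membered oxolane into the six-membered dihydropyran as oxocarbenium ion 9; transfer of the C6 proton to the alkoxide, shuttled by the hindered pyridine, aromatises the ring and frees the catalyst. The closest known reaction types are the Cu(II)–box-catalysed enantioselective carbonyl–ene reaction of 2,3-diketo esters with 1,1-disubstituted alkenes and the acid-induced semibenzene–benzene (dienol–benzene) rearrangement; what is new is their merger, with a carbonyl carbon instead of a proton as the triggering electrophile. No ring is closed by cyclisation: the chroman heterocycle results from a 5-to-6 ring expansion by bond migration, and the carbocycle is only rearomatised. The one new stereocentre is controlled by the tert-butyl groups of the ligand, which shield the re face of the chelated ketone, and the transient sp3 centre C6 of 9 is erased on aromatisation. The step needs C- over O-migration (secured by the ether oxygen, which stays on C5 and stabilises the cation left behind as in quinol rearrangements, so that the side chain ends para to O), attack at the central rather than a flanking carbonyl (secured by its double activation), and addition faster than ionisation of the spiro C–O bond or protonation of 4 (secured by low temperature, sieves, the proton scavenger and the order of addition).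

Step 7
Reactants: 10 methyl (2R)-2-[(2,2-dimethyl-3,4-dihydro-2H-chromen-6-yl)methyl]-2-hydroxy-3-oxo-3-phenylpropanoate; 11 benzyloxyacetyl chloride
Product: 12 methyl (2R)-2-{[2-(benzyloxy)acetyl]oxy}-2-[(2,2-dimethyl-3,4-dihydro-2H-chromen-6-yl)methyl]-3-oxo-3-phenylpropanoate
Conditions: pyridine, DMAP (cat.), CH2Cl2, 0 °C to rt
Reagents that add atoms: none
Why: DMAP-catalysed O-acylation of the tertiary alcohol with an unhindered acid chloride, in a medium too weakly basic for retro-Claisen cleavage or an α-ketol shift, so the stereocentre is untouched.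

Step 8
Reactants: 12 methyl (2R)-2-{[2-(benzyloxy)acetyl]oxy}-2-[(2,2-dimethyl-3,4-dihydro-2H-chromen-6-yl)methyl]-3-oxo-3-phenylpropanoate
Product: 14 methyl (2R)-4-(benzyloxy)-2-[(2,2-dimethyl-3,4-dihydro-2H-chromen-6-yl)methyl]-5-oxo-3-phenyl-2,5-dihydrofuran-2-carboxylate, via aldol lactone 13 (not isolated)
Conditions: DBU, 4 Å MS, MeCN, rt to 50 °C
Reagents that add atoms: none
Why: Intramolecular aldol (Knoevenagel-type) condensation of an α-(alkoxyacetoxy) aryl ketone, the standard entry to 3-alkoxy-4-aryl-5,5-disubstituted 2(5H)-furanones: 5-exo-trig attack of the ester enolate on the benzoyl C=O gives 13, E1cB loss of water gives the phenyl-conjugated butenolide, and the quaternary centre has no acidic hydrogen and cannot epimerise.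

Step 9
Reactants: 14 methyl (2R)-4-(benzyloxy)-2-[(2,2-dimethyl-3,4-dihydro-2H-chromen-6-yl)methyl]-5-oxo-3-phenyl-2,5-dihydrofuran-2-carboxylate
Product: 15 4'-dehydroxy aspernolide A, methyl (2R)-2-[(2,2-dimethyl-3,4-dihydro-2H-chromen-6-yl)methyl]-4-hydroxy-5-oxo-3-phenyl-2,5-dihydrofuran-2-carboxylate
Conditions: H2 (1 atm), 10% Pd/C, EtOAc, rt, stopped after one equivalent of H2
Reagents that add atoms: none
Why: Hydrogenolysis of the benzyl enol ether over Pd/C, under which the tetrasubstituted C3=C4 bond, the hindered lactone C–O bond, the methyl ester and the chroman should be inert and the stereocentre is not affected.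

Compound list
1 | 4-(4-hydroxyphenyl)butan-2-one (raspberry ketone) | CC(=O)CCc1ccc(O)cc1 | starting material
2 | 4-(3-hydroxy-3-methylbutyl)phenol | CC(C)(O)CCc1ccc(O)cc1 | intermediate
3 | 2,2-dimethyl-1-oxaspiro[4.5]deca-6,9-dien-8-one | CC1(C)CCC2(O1)C=CC(=O)C=C2 | intermediate
4 | 2,2-dimethyl-8-methylidene-1-oxaspiro[4.5]deca-6,9-diene (semibenzene-type triene) | CC1(C)CCC2(O1)C=CC(=C)C=C2 | intermediate
5 | methyl 3-oxo-3-phenylpropanoate (methyl benzoylacetate) | COC(=O)CC(=O)c1ccccc1 | starting material
6 | methyl 2-diazo-3-oxo-3-phenylpropanoate | COC(=O)C(=[N+]=[N-])C(=O)c1ccccc1 | intermediate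
7 | methyl 2,3-dioxo-3-phenylpropanoate | COC(=O)C(=O)C(=O)c1ccccc1 | intermediate
8 | spiro cyclohexadienyl cation, (R)-alkoxide zwitterion drawn without copper (not isolated) | COC(=O)[C@](CC1=C[CH+]C2(CCC(C)(C)O2)C=C1)([O-])C(=O)c1ccccc1 | intermediate
9 | ring-expanded oxocarbenium ion, (R)-alkoxide zwitterion drawn without copper (not isolated) | COC(=O)[C@](CC1=CC2CCC(C)(C)[O+]=C2C=C1)([O-])C(=O)c1ccccc1 | intermediate
10 | methyl (2R)-2-[(2,2-dimethyl-3,4-dihydro-2H-chromen-6-yl)methyl]-2-hydroxy-3-oxo-3-phenylpropanoate | COC(=O)[C@](Cc1ccc2c(c1)CCC(C)(C)O2)(O)C(=O)c1ccccc1 | intermediate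
11 | benzyloxyacetyl chloride | O=C(Cl)COCc1ccccc1 | starting material
12 | methyl (2R)-2-{[2-(benzyloxy)acetyl]oxy}-2-[(2,2-dimethyl-3,4-dihydro-2H-chromen-6-yl)methyl]-3-oxo-3-phenylpropanoate | COC(=O)[C@](Cc1ccc2c(c1)CCC(C)(C)O2)(OC(=O)COCc1ccccc1)C(=O)c1ccccc1 | intermediate
13 | aldol lactone, methyl (2R)-4-(benzyloxy)-2-[(2,2-dimethylchroman-6-yl)methyl]-3-hydroxy-5-oxo-3-phenyloxolane-2-carboxylate, C3/C4 epimers (not isolated) | COC(=O)[C@]1(Cc2ccc3c(c2)CCC(C)(C)O3)OC(=O)C(OCc2ccccc2)C1(O)c1ccccc1 | intermediate
14 | methyl (2R)-4-(benzyloxy)-2-[(2,2-dimethyl-3,4-dihydro-2H-chromen-6-yl)methyl]-5-oxo-3-phenyl-2,5-dihydrofuran-2-carboxylate | COC(=O)[C@]1(Cc2ccc3c(c2)CCC(C)(C)O3)OC(=O)C(OCc2ccccc2)=C1c1ccccc1 | intermediate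
15 | 4'-dehydroxy aspernolide A | COC(=O)[C@]1(Cc2ccc3c(c2)CCC(C)(C)O3)OC(=O)C(O)=C1c1ccccc1 | target

Total step count: 9. Longest linear sequence: 7 steps (1, 2, 3, 6, 7, 8, 9); the branch 5 to 7 takes 2 steps.

Steps most likely to fail

Step 6 (proposed new method).
- The Lewis acid may ionise the spiro C–O bond of 4.
- Traces of acid may protonate 4 and rearrange it before the C–C bond forms.
- Cu(II) may oxidise the electron-rich triene by single-electron transfer.
- An uncatalysed background addition, or binding of 7 through its other carbonyl pair, may erode facial selectivity.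
- Fallback (known chemistry only): it sets out from 3 and keeps the ring expansion but triggers it with a proton. A dienone–phenol rearrangement (TFA or BF3·OEt2, CH2Cl2) with the same C4 shift should give 2,2-dimethylchroman-6-ol F1. Tf2O/pyridine converts this into 2,2-dimethylchroman-6-yl trifluoromethanesulfonate F2. F2 then undergoes Heck arylation of the commercial Morita–Baylis–Hillman adduct methyl 2-[hydroxy(phenyl)methyl]acrylate (Pd(OAc)2, dppp, Et3N, DMF). This reaction is known to end by β-hydride elimination toward the carbinol, and should give racemic methyl 2-[(2,2-dimethylchroman-6-yl)methyl]-3-oxo-3-phenylpropanoate F3. Catalytic enantioselective α-hydroxylation of this 2-substituted β-keto ester (TADDOLato–Ti(IV) catalyst, N-sulfonyloxaziridine) then sets the stereocentre and comes back to the route at 10.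

Step 3.
- The triene may be lost on isolation through ionisation of its doubly allylic ether and aromatisation.
- The olefination of the hindered dienone may stall at the betaine.
- Fallback: it sets out from 3 and uses a two-stage Peterson olefination. 1,2-Addition of Me3SiCH2Li (THF, −78 °C) should give the storable 2,2-dimethyl-8-[(trimethylsilyl)methyl]-1-oxaspiro[4.5]deca-6,9-dien-8-ol F4 (cis/trans mixture, of no consequence). KH in THF eliminates it under purely basic conditions directly before use, and the route is rejoined at 4.

Step 8.
- The enolate may attack the methyl ester instead of the ketone (Dieckmann closure).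
- Acyl transfer or retro-Claisen loss of the benzoyl group may compete.
- Dehydration of the aldol may be sluggish.
- Fallback: it sets out from 10, which is esterified with 2-(benzyloxy)-2-(diethoxyphosphoryl)acetic acid (DCC, DMAP, CH2Cl2). This gives methyl (2R)-2-{[2-(benzyloxy)-2-(diethoxyphosphoryl)acetyl]oxy}-2-[(2,2-dimethylchroman-6-yl)methyl]-3-oxo-3-phenylpropanoate F5. An intramolecular Horner–Wadsworth–Emmons olefination (LiCl, DBU, MeCN, Masamune–Roush conditions) is chemoselective for the ketone and irreversible. It closes the butenolide and comes back to the route at 14.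

Further compounds
F1 | step 6 | 2,2-dimethylchroman-6-ol | CC1(C)CCc2cc(O)ccc2O1
F2 | step 6 | 2,2-dimethylchroman-6-yl trifluoromethanesulfonate | CC1(C)CCc2cc(OS(=O)(=O)C(F)(F)F)ccc2O1
F3 | step 6 | methyl 2-[(2,2-dimethylchroman-6-yl)methyl]-3-oxo-3-phenylpropanoate (racemic) | COC(=O)C(Cc1ccc2c(c1)CCC(C)(C)O2)C(=O)c1ccccc1
F4 | step 3 | 2,2-dimethyl-8-[(trimethylsilyl)methyl]-1-oxaspiro[4.5]deca-6,9-dien-8-ol | CC1(C)CCC2(O1)C=CC(O)(C[Si](C)(C)C)C=C2
F5 | step 8 | methyl (2R)-2-{[2-(benzyloxy)-2-(diethoxyphosphoryl)acetyl]oxy}-2-[(2,2-dimethylchroman-6-yl)methyl]-3-oxo-3-phenylpropanoate | COC(=O)[C@](Cc1ccc2c(c1)CCC(C)(C)O2)(OC(=O)C(OCc1ccccc1)P(=O)(OCC)OCC)C(=O)c1ccccc1
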